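**Plan**
- Cuts: first the two CH2–C(ipso) bonds to phenyl rings C and D, then the methine–C2 bond to ring B, and last the terminal CH2 of the acryloyl group and the two-carbon extension on the ring A aldehyde.
- Enabling feature: the unit CH2CH2Ph occurs twice, on the carbonyl carbon of the ring A ketone and on the methine carbon between rings A and B. Both arms therefore trace back to terminal vinyl groups (ArCO–CH=CH2 and CH–CH=CH2) on one core, plus iodobenzene.
- Forward: no ring is built. Ring A (2-methylphloroglucinol) is acetylated, formylated and benzylated, the aldehyde becomes a cinnamyl carbonate, ring B (syncarpic acid) is attached, the acetyl group is methylenated, and rings C and D are attached together.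
- Stereochemistry: the only stereocentre, the (R)-methine, is set by a branched-selective iridium/phosphoramidite allylic alkylation and is not touched afterwards.
- Protection: the three phenols and the ring B enol stay benzyl ethers until the last step, where one hydrogenation saturates both alkenes and frees all four oxygens.

Key step: step 10

Remark on supply: syncarpic acid is taken as a purchasable compound.
Remark on induction: in step 7 the (Ra,R,R) ligand is taken to open the Re face of the aryl-bearing allyl carbon, by analogy with stabilised nucleophiles adding to cinnamyl carbonates under this catalyst type; the mirror-image ligand is equally available if the correlation proves opposite.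

Step 1
Reactants: 1 2-methylphloroglucinol
Product: 2 1-(2,4,6-trihydroxy-3-methylphenyl)ethan-1-one
Conditions: Ac2O (1.05 equiv), BF3·OEt2 (solvent), 0 → 60 °C; then H2O
Reagents that add atoms: acetic anhydride CC(=O)OC(C)=O
Why: Friedel–Crafts C-acylation, in which the two free ring carbons of 1 are equivalent and strongly activated by three hydroxyl groups, while the first acetyl group deactivates the ring enough for one equivalent of anhydride to stop at the monoketone.

Step 2
Reactants: 2 1-(2,4,6-trihydroxy-3-methylphenyl)ethan-1-one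
Product: 4 3-acetyl-2,4,6-trihydroxy-5-methylbenzaldehyde, via aryl iminium chloride 3 (not isolated)
Conditions: POCl3 (1.1 equiv), DMF (1.5 equiv), EtOAc, 0 °C → rt; then H2O, rt
Reagents that add atoms: N,N-dimethylformamide CN(C)C=O; water O
Why: Vilsmeier–Haack formylation, in which the last free ring carbon of the acylphloroglucinol is still nucleophilic enough to take up the chloroiminium ion at or below room temperature, where attack of the reagent on the acetyl methyl group (the path to 3-formylchromones) should remain slow.

Step 3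
Reactants: 4 3-acetyl-2,4,6-trihydroxy-5-methylbenzaldehyde
Product: 5 3-acetyl-2,4,6-tris(benzyloxy)-5-methylbenzaldehyde
Conditions: BnBr (4 equiv), K2CO3 (5 equiv), DMF, 60 °C
Reagents that add atoms: benzyl bromide BrCc1ccccc1
Why: Williamson etherification, in which every ring carbon is already substituted so that C-benzylation would cost the aromaticity, and warming in a dipolar aprotic solvent should carry all three chelated phenoxides through to their ethers.

Step 4
Reactants: 5 3-acetyl-2,4,6-tris(benzyloxy)-5-methylbenzaldehyde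
Product: 6 (E)-3-[3-acetyl-2,4,6-tris(benzyloxy)-5-methylphenyl]prop-2-enal
Conditions: Ph3P=CHCHO (1.1 equiv), toluene, 90 °C
Reagents that add atoms: (triphenylphosphoranylidene)acetaldehyde O=CC=P(c1ccccc1)(c1ccccc1)c1ccccc1
Why: Wittig olefination with a stabilised ylide, which gives the E-enal, attacks only the aldehyde and ignores the twisted di-ortho-substituted methyl ketone, a near-stoichiometric charge limiting a second homologation.

Step 5
Reactants: 6 (E)-3-[3-acetyl-2,4,6-tris(benzyloxy)-5-methylphenyl]prop-2-enal
Product: 7 1-{2,4,6-tris(benzyloxy)-3-[(E)-3-hydroxyprop-1-enyl]-5-methylphenyl}ethan-1-one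
Conditions: NaBH4 (0.5 equiv), THF–MeOH, −20 °C
Reagents that add atoms: none
Why: Chemoselective 1,2-reduction by borohydride, since an unhindered enal is reduced far faster than an aryl methyl ketone shielded by two ortho benzyloxy groups, so low temperature and a limited hydride charge should spare the acetyl group.

Step 6
Reactants: 7 1-{2,4,6-tris(benzyloxy)-3-[(E)-3-hydroxyprop-1-enyl]-5-methylphenyl}ethan-1-one
Product: 8 (E)-3-[3-acetyl-2,4,6-tris(benzyloxy)-5-methylphenyl]allyl methyl carbonate
Conditions: ClCO2Me (1.5 equiv), pyridine (3 equiv), CH2Cl2, 0 °C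
Reagents that add atoms: methyl chloroformate COC(=O)Cl
Why: O-acylation of a primary allylic alcohol with a chloroformate, run under basic conditions so that the electron-rich cinnamyl system cannot ionise.

Step 7
Reactants: 8 (E)-3-[3-acetyl-2,4,6-tris(benzyloxy)-5-methylphenyl]allyl methyl carbonate; 9 syncarpic acid (2,2,4,4-tetramethylcyclohexane-1,3,5-trione)
Product: 11 2-{(R)-1-[3-acetyl-2,4,6-tris(benzyloxy)-5-methylphenyl]allyl}-3-hydroxy-4,4,6,6-tetramethylcyclohex-2-ene-1,5-dione, via caesium enolate of the adduct 10 (not isolated)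
Conditions: [Ir(cod)Cl]2 (2.5 mol %), (Ra)-binaphthyl-2,2'-diyl N,N-bis[(R)-1-(2-methoxyphenyl)ethyl]phosphoramidite (5 mol %), n-PrNH2, THF, 50 °C, then evaporation (catalyst activation); 8, 9 (1.3 equiv), Cs2CO3 (1.3 equiv), THF, 50 °C; 1 M HCl work-up
Reagents that add atoms: none
Why: Iridium-catalysed asymmetric allylic alkylation of a stabilised enolate, in which the cyclometallated iridium–phosphoramidite complex ionises the linear carbonate to an allyl complex that soft carbon nucleophiles attack anti to the metal at the aryl-bearing terminus, the ligand exposing the Re face of that carbon so that the methine is set as R, the o-anisyl ligand being the variant that copes best with ortho-alkoxy cinnamyl carbonates, and the adduct being stored as its caesium enolate, which cannot ionise again.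

Step 8
Reactants: 11 2-{(R)-1-[3-acetyl-2,4,6-tris(benzyloxy)-5-methylphenyl]allyl}-3-hydroxy-4,4,6,6-tetramethylcyclohex-2-ene-1,5-dione
Product: 12 2-{(R)-1-[3-acetyl-2,4,6-tris(benzyloxy)-5-methylphenyl]allyl}-3-(benzyloxy)-4,4,6,6-tetramethylcyclohex-2-ene-1,5-dione
Conditions: BnBr (1.3 equiv), Cs2CO3 (1.5 equiv), DMF, rt
Reagents that add atoms: benzyl bromide BrCc1ccccc1
Why: Williamson-type O-alkylation of a vinylogous acid, which should go to oxygen because C2 of ring B already carries the bulky arylallyl group between two carbonyl carbons that each adjoin a gem-dimethyl carbon, and which can give only one constitutional product because rotation about the methine–C2 bond interchanges the two enolate oxygens.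

Step 9
Reactants: 12 2-{(R)-1-[3-acetyl-2,4,6-tris(benzyloxy)-5-methylphenyl]allyl}-3-(benzyloxy)-4,4,6,6-tetramethylcyclohex-2-ene-1,5-dione
Product: 16 bis-vinyl core 2-{(R)-1-[3-acryloyl-2,4,6-tris(benzyloxy)-5-methylphenyl]allyl}-3-(benzyloxy)-4,4,6,6-tetramethylcyclohex-2-ene-1,5-dione, via lithium enolate 13 (not isolated), via Mannich base 14 (not isolated), via trimethylammonium iodide 15 (not isolated)
Conditions: LiN(SiMe3)2 (1.05 equiv), THF, −78 °C; [CH2=NMe2]I (1.3 equiv), −78 °C → rt; MeI (5 equiv), CH2Cl2, rt; sat. aq NaHCO3, CH2Cl2, rt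
Reagents that add atoms: dimethyl(methylidene)ammonium iodide (Eschenmoser's salt) C=[N+](C)C.[I-]
Why: Mannich aminomethylation followed by quaternisation and Hofmann-type (E1cB) elimination, in which the acetyl methyl group holds the only kinetically acidic protons of 12 (ring B has no α-hydrogen left and the methine is crowded), the small iminium ion can reach the hindered enolate, and the ammonium salt loses trimethylamine under bicarbonate, which is mild enough for the aryl vinyl ketone and harmless to the stereocentre.

Step 10
Reactants: 16 bis-vinyl core 2-{(R)-1-[3-acryloyl-2,4,6-tris(benzyloxy)-5-methylphenyl]allyl}-3-(benzyloxy)-4,4,6,6-tetramethylcyclohex-2-ene-1,5-dione; 17 iodobenzene (3 equiv)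
Product: 19 bis-styryl compound 3-(benzyloxy)-4,4,6,6-tetramethyl-2-{(R,E)-3-phenyl-1-[2,4,6-tris(benzyloxy)-3-methyl-5-((E)-3-phenylacryloyl)phenyl]allyl}cyclohex-2-ene-1,5-dione, via mono-arylated chalcone 18 (not isolated)
Conditions: Pd(OAc)2 (10 mol %), PPh3 (20 mol %), Ag2CO3 (2 equiv), BHT (5 mol %), MeCN, 70 °C, dark
Reagents that add atoms: none
Why: This is a Mizoroki–Heck arylation run twice in one flask: zerovalent palladium formed from Pd(OAc)2 and PPh3 inserts into the C–I bond of 17, silver removes iodide to leave a cationic phenylpalladium species, each monosubstituted alkene inserts syn with phenyl going to its CH2 terminus, and syn β-hydride elimination releases the E-alkene. The closest known reactions are the arylation of aryl vinyl ketones to chalcones and of allylically branched 1-alkenes to E-styrenes; the electron-poor acryloyl arm should react first (18) and the shielded vinyl arm second, hence the excess of 17 and the generous catalyst loading. No ring closes and no stereocentre is created; the two new C(sp2)–C(aryl) bonds attach rings C and D, and both alkene geometries follow from the syn-insertion/syn-elimination sequence. For regioselectivity, polarisation sends phenyl to the β-carbon of the enone, and the crowded methine next to the other alkene rules out arylation at its internal carbon. On the methine arm, elimination must go toward the new benzylic CH2 and not toward the hydrogen on the stereocentre: the first gives a phenyl-conjugated alkene from an accessible rotamer, the second needs rings A and B eclipsed against palladium, and Ag2CO3 strips the hydride from palladium before it can re-add and walk the double bond into the stereocentre. The benzyl cap on the ring B enol makes the substrate fit for this step, since it removes the oxygen nucleophile that would attack the palladium-bound vinyl group (dihydrofuran formation) or the enone (Michael addition), and it blocks ionisation of the allylic methine–ring B bond by zerovalent palladium.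

Step 11
Reactants: 19 bis-styryl compound 3-(benzyloxy)-4,4,6,6-tetramethyl-2-{(R,E)-3-phenyl-1-[2,4,6-tris(benzyloxy)-3-methyl-5-((E)-3-phenylacryloyl)phenyl]allyl}cyclohex-2-ene-1,5-dione
Product: 20 target 3-hydroxy-4,4,6,6-tetramethyl-2-{(R)-3-phenyl-1-[2,4,6-trihydroxy-3-methyl-5-(3-phenylpropanoyl)phenyl]propyl}cyclohex-2-ene-1,5-dione
Conditions: H2 (1 atm), 10% Pd/C, EtOAc–MeOH, rt
Reagents that add atoms: none
Why: Heterogeneous catalytic hydrogenation with hydrogenolysis, in which the two disubstituted alkenes are saturated quickly, the three aryl benzyl ethers and the vinylogous benzyl ester are cleaved to toluene, the chelated aryl ketone, the hindered ring B carbonyls and the tetrasubstituted enol double bond are inert at one atmosphere, and the neutral medium at room temperature avoids retro-Michael loss of configuration at the (R)-methine.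

**Compound list**
1 | 2-methylphloroglucinol (2-methylbenzene-1,3,5-triol) | Cc1c(O)cc(O)cc1O | starting material
2 | 1-(2,4,6-trihydroxy-3-methylphenyl)ethan-1-one | CC(=O)c1c(O)cc(O)c(C)c1O | intermediate
3 | [(3-acetyl-2,4,6-trihydroxy-5-methylphenyl)methylidene]dimethylammonium chloride | CC(=O)c1c(O)c(C)c(O)c(C=[N+](C)C)c1O.[Cl-] | intermediate
4 | 3-acetyl-2,4,6-trihydroxy-5-methylbenzaldehyde | CC(=O)c1c(O)c(C)c(O)c(C=O)c1O | intermediate
5 | 3-acetyl-2,4,6-tris(benzyloxy)-5-methylbenzaldehyde | CC(=O)c1c(OCc2ccccc2)c(C)c(OCc2ccccc2)c(C=O)c1OCc1ccccc1 | intermediate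
6 | (E)-3-[3-acetyl-2,4,6-tris(benzyloxy)-5-methylphenyl]prop-2-enal | CC(=O)c1c(OCc2ccccc2)c(C)c(OCc2ccccc2)c(/C=C/C=O)c1OCc1ccccc1 | intermediate
7 | 1-{2,4,6-tris(benzyloxy)-3-[(E)-3-hydroxyprop-1-enyl]-5-methylphenyl}ethan-1-one | CC(=O)c1c(OCc2ccccc2)c(C)c(OCc2ccccc2)c(/C=C/CO)c1OCc1ccccc1 | intermediate
8 | (E)-3-[3-acetyl-2,4,6-tris(benzyloxy)-5-methylphenyl]allyl methyl carbonate | CC(=O)c1c(OCc2ccccc2)c(C)c(OCc2ccccc2)c(/C=C/COC(=O)OC)c1OCc1ccccc1 | intermediate
9 | syncarpic acid (2,2,4,4-tetramethylcyclohexane-1,3,5-trione) | CC1(C)C(=O)CC(=O)C(C)(C)C1=O | starting material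
10 | caesium enolate of adduct 11, (R) | CC(=O)c1c(OCc2ccccc2)c(C)c(OCc2ccccc2)c([C@@H](C=C)C2=C([O-])C(C)(C)C(=O)C(C)(C)C2=O)c1OCc1ccccc1.[Cs+] | intermediate
11 | 2-{(R)-1-[3-acetyl-2,4,6-tris(benzyloxy)-5-methylphenyl]allyl}-3-hydroxy-4,4,6,6-tetramethylcyclohex-2-ene-1,5-dione | CC(=O)c1c(OCc2ccccc2)c(C)c(OCc2ccccc2)c([C@@H](C=C)C2=C(O)C(C)(C)C(=O)C(C)(C)C2=O)c1OCc1ccccc1 | intermediate
12 | 2-{(R)-1-[3-acetyl-2,4,6-tris(benzyloxy)-5-methylphenyl]allyl}-3-(benzyloxy)-4,4,6,6-tetramethylcyclohex-2-ene-1,5-dione | CC(=O)c1c(OCc2ccccc2)c(C)c(OCc2ccccc2)c([C@@H](C=C)C2=C(OCc3ccccc3)C(C)(C)C(=O)C(C)(C)C2=O)c1OCc1ccccc1 | intermediate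
13 | lithium enolate of the acetyl group of 12, (R) | [Li+].C=C([O-])c1c(OCc2ccccc2)c(C)c(OCc2ccccc2)c([C@@H](C=C)C2=C(OCc3ccccc3)C(C)(C)C(=O)C(C)(C)C2=O)c1OCc1ccccc1 | intermediate
14 | Mannich base, 3-(dimethylamino)propanoyl analogue of 12, (R) | CN(C)CCC(=O)c1c(OCc2ccccc2)c(C)c(OCc2ccccc2)c([C@@H](C=C)C2=C(OCc3ccccc3)C(C)(C)C(=O)C(C)(C)C2=O)c1OCc1ccccc1 | intermediate
15 | trimethylammonium iodide of 14, (R) | C[N+](C)(C)CCC(=O)c1c(OCc2ccccc2)c(C)c(OCc2ccccc2)c([C@@H](C=C)C2=C(OCc3ccccc3)C(C)(C)C(=O)C(C)(C)C2=O)c1OCc1ccccc1.[I-] | intermediate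
16 | bis-vinyl core, 2-{(R)-1-[3-acryloyl-2,4,6-tris(benzyloxy)-5-methylphenyl]allyl}-3-(benzyloxy)-4,4,6,6-tetramethylcyclohex-2-ene-1,5-dione | C=CC(=O)c1c(OCc2ccccc2)c(C)c(OCc2ccccc2)c([C@@H](C=C)C2=C(OCc3ccccc3)C(C)(C)C(=O)C(C)(C)C2=O)c1OCc1ccccc1 | intermediate
17 | iodobenzene | Ic1ccccc1 | starting material
18 | mono-arylated chalcone, (E)-3-phenylacryloyl arm formed and vinyl arm intact, (R) | O=C(/C=C/c1ccccc1)c1c(OCc2ccccc2)c(C)c(OCc2ccccc2)c([C@@H](C=C)C2=C(OCc3ccccc3)C(C)(C)C(=O)C(C)(C)C2=O)c1OCc1ccccc1 | intermediate
19 | bis-styryl compound, (E)-chalcone arm and (E)-styryl arm on the tetrabenzyl core, (R) | O=C(/C=C/c1ccccc1)c1c(OCc2ccccc2)c(C)c(OCc2ccccc2)c([C@@H](/C=C/c2ccccc2)C2=C(OCc3ccccc3)C(C)(C)C(=O)C(C)(C)C2=O)c1OCc1ccccc1 | intermediate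
20 | 3-hydroxy-4,4,6,6-tetramethyl-2-{(R)-3-phenyl-1-[2,4,6-trihydroxy-3-methyl-5-(3-phenylpropanoyl)phenyl]propyl}cyclohex-2-ene-1,5-dione (CNP0236721.1) | Cc1c(O)c(C(=O)CCc2ccccc2)c(O)c([C@@H](CCc2ccccc2)C2=C(O)C(C)(C)C(=O)C(C)(C)C2=O)c1O | target

**Step count**
Total steps: 11. Longest linear sequence: 11 steps (1 → 20); 9 and 17 enter as purchased compounds.

**Steps most likely to fail**

Step 7. The two ortho benzyloxy groups may slow ionisation of the carbonate and erode both the preference for the branched position and the facial selectivity, and allylation on oxygen may compete. The fallback sets out from 7 and 9. A Mitsunobu reaction (PPh3, DIAD, THF, 0 °C → rt) joins them through oxygen to give the O-cinnamyl enol ether F1. Heating in toluene at reflux then triggers a [3,3] Claisen rearrangement, which creates the same methine–C2 bond without any metal and gives the racemic adduct F2. Preparative chromatography on a chiral stationary phase separates 11 from the (S)-adduct F3. The route is rejoined at 11.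

Step 10. The reaction may stall after the first arylation because the second alkene is shielded. The enone arm may also polymerise, and β-hydride elimination or hydride re-addition may move the double bond into the stereocentre. The fallback sets out from 16 and replaces aryl–alkene bond formation by alkene exchange. It is a two-directional cross-metathesis with excess styrene, using the second-generation Hoveyda–Grubbs catalyst (H2IMes)Cl2Ru(=CH-C6H4-2-OiPr) with 1,4-benzoquinone in toluene at 50 °C. Both vinyl termini are swapped for E-CHPh with loss of ethene. No new compound appears and the route is rejoined at 19.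

Step 9. Aminomethylation of the hindered enolate may be incomplete or may occur twice. The liberated aryl vinyl ketone may also oligomerise or take the amine back up during the elimination. The fallback sets out from 12 and uses an aldol–dehydration logic. Me3SiOTf and Et3N in CH2Cl2 at 0 °C give the trimethylsilyl enol ether F4. A Mukaiyama aldol reaction with aqueous formaldehyde under Yb(OTf)3 in THF–H2O gives the β-hydroxy ketone F5. MsCl and Et3N in CH2Cl2 at 0 °C form the mesylate F6, which eliminates in the same flask. The route is rejoined at 16.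

**Further compounds**
F1 | step 7 | O-cinnamyl enol ether, 3-{(E)-3-[3-acetyl-2,4,6-tris(benzyloxy)-5-methylphenyl]allyloxy}-4,4,6,6-tetramethylcyclohex-2-ene-1,5-dione | CC(=O)c1c(OCc2ccccc2)c(C)c(OCc2ccccc2)c(/C=C/COC2=CC(=O)C(C)(C)C(=O)C2(C)C)c1OCc1ccccc1
F2 | step 7 | racemic adduct (racemate of 11) | CC(=O)c1c(OCc2ccccc2)c(C)c(OCc2ccccc2)c(C(C=C)C2=C(O)C(C)(C)C(=O)C(C)(C)C2=O)c1OCc1ccccc1
F3 | step 7 | (S)-adduct (enantiomer of 11) | CC(=O)c1c(OCc2ccccc2)c(C)c(OCc2ccccc2)c([C@H](C=C)C2=C(O)C(C)(C)C(=O)C(C)(C)C2=O)c1OCc1ccccc1
F0 | step 10 | none | none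
F4 | step 9 | trimethylsilyl enol ether of 12, (R) | C=C(O[Si](C)(C)C)c1c(OCc2ccccc2)c(C)c(OCc2ccccc2)c([C@@H](C=C)C2=C(OCc3ccccc3)C(C)(C)C(=O)C(C)(C)C2=O)c1OCc1ccccc1
F5 | step 9 | β-hydroxy ketone, 3-hydroxypropanoyl analogue of 12, (R) | OCCC(=O)c1c(OCc2ccccc2)c(C)c(OCc2ccccc2)c([C@@H](C=C)C2=C(OCc3ccccc3)C(C)(C)C(=O)C(C)(C)C2=O)c1OCc1ccccc1
F6 | step 9 | mesylate of F5, (R) | CS(=O)(=O)OCCC(=O)c1c(OCc2ccccc2)c(C)c(OCc2ccccc2)c([C@@H](C=C)C2=C(OCc3ccccc3)C(C)(C)C(=O)C(C)(C)C2=O)c1OCc1ccccc1
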